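**Retrosynthetic overview**
1. Target 44 ← acetylation of lactone triol 43 ← oxidative γ-lactonisation (C19 → O7) of macrocyclic pentaol 41; the lactone is the last ring formed.
2. Ten-membered ring ← intramolecular Nozaki–Hiyama–Kishi closure of C6–C7 in (Z)-vinyl iodide/α-silyloxy aldehyde 35; ring A is present from the start, the carbocycle is second.
3. C8/C17 ← Sharpless epoxidation and methylcuprate opening of allylic alcohol 30; C8–C9 ← Cr/Ni coupling of aldehyde 25 with vinyl iodide 19, then oxidation and Felkin reduction.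
4. Key C1–C2 bond ← intermolecular aldol of the C1 enolate (from cuprate 1,4-addition to enone 6) with aldehyde 14, which sets C10, C1 and C2; C14 ← anti-selective hydroxyl-directed reduction.
5. Building blocks: 1,4-dioxaspiro[4.5]dec-6-en-8-one (ring A), propargyl alcohol (C3–C6, C16), but-2-yne-1,4-diol (C7, C8, C17, C19).

Assumption: briarane numbering is used for all intermediates (ring A = C1, C10–C14; C15 on C1, C16 on C5, C18 on C17, C19 lactone carbonyl, C20 on C11; Me-15 is β), and 26 is carried as a C9 epimer mixture.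

**Fragment A (enone 6)**

Step 1
Reactants: 1 1,4-dioxaspiro[4.5]dec-6-en-8-one
Product: 2 (8R)-1,4-dioxaspiro[4.5]dec-6-en-8-ol
Conditions: (S)-2-methyl-CBS-oxazaborolidine (10 mol%), BH3·SMe2, THF, −30 °C; MeOH quench
Reagents that add atoms: none
Why: Corey–Bakshi–Shibata reduction, in which the alkenyl arm acts as the large group so that hydride delivery gives the (R)-allylic alcohol (the later C11 control element).

Step 2
Reactants: 2 (8R)-1,4-dioxaspiro[4.5]dec-6-en-8-ol
Product: 3 (8R)-8-[(4-methoxybenzyl)oxy]-1,4-dioxaspiro[4.5]dec-6-ene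
Conditions: NaH, PMBCl, Bu4NI (cat.), THF/DMF, 0 °C → rt
Reagents that add atoms: 4-methoxybenzyl chloride (COc1ccc(CCl)cc1)
Why: Williamson etherification of the alkoxide, with no change at the stereocentre.

Step 3
Reactants: 3 (8R)-8-[(4-methoxybenzyl)oxy]-1,4-dioxaspiro[4.5]dec-6-ene
Product: 4 (4R)-4-[(4-methoxybenzyl)oxy]cyclohex-2-en-1-one
Conditions: 1 M HCl, THF, rt
Reagents that add atoms: water (O)
Why: Acid-catalysed ketal hydrolysis unmasks the enone conjugated to the existing alkene while the PMB ether survives dilute acid.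

Step 4
Reactants: 4 (4R)-4-[(4-methoxybenzyl)oxy]cyclohex-2-en-1-one
Product: 5 (4R)-2-iodo-4-[(4-methoxybenzyl)oxy]cyclohex-2-en-1-one
Conditions: I2, pyridine, CH2Cl2, 0 °C → rt
Reagents that add atoms: iodine (II)
Why: Johnson α-iodination of the enone (pyridine conjugate addition, iodination, elimination).

Step 5
Reactants: 5 (4R)-2-iodo-4-[(4-methoxybenzyl)oxy]cyclohex-2-en-1-one
Product: 6 (4R)-4-[(4-methoxybenzyl)oxy]-2-methylcyclohex-2-en-1-one
Conditions: Me2Zn, Pd(PPh3)4 (5 mol%), THF, 0 °C → rt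
Reagents that add atoms: dimethylzinc (C[Zn]C)
Why: Negishi cross-coupling of the α-iodoenone under neutral conditions, which avoids β-elimination of the γ-alkoxy group.

**Fragment B (aldehyde 14)**

Step 6
Reactants: 7 prop-2-yn-1-ol
Product: 9 (2Z)-3-iodo-2-methylprop-2-en-1-ol, via alkenylmagnesium alkoxide 8 (not isolated)
Conditions: MeMgBr (2.5 equiv), CuI (10 mol%), THF, −10 °C → rt; then I2, −78 → 0 °C
Reagents that add atoms: methylmagnesium bromide (C[Mg]Br); iodine (II)
Why: Copper-catalysed anti-carbomagnesiation of the propargylic alkoxide gives the chelated (Z)-alkenylmagnesium, and iodinolysis with retention puts iodine cis to the CH2O arm.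

Step 7
Reactants: 9 (2Z)-3-iodo-2-methylprop-2-en-1-ol
Product: 11 (2Z)-2-methyl-3-(trimethylsilyl)prop-2-en-1-ol, via bis-silyl compound 10 (not isolated)
Conditions: n-BuLi (1.05 equiv), Et2O, −78 °C; t-BuLi (2.1 equiv); Me3SiCl (2.5 equiv), −78 °C → rt; then K2CO3, MeOH
Reagents that add atoms: chlorotrimethylsilane (C[Si](C)(C)Cl)
Why: Lithium–iodine exchange with retention of geometry and C-silylation mask the later vinyl iodide as a cuprate-stable vinylsilane, and methanolysis frees the O-silyl ether.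

Step 8
Reactants: 11 (2Z)-2-methyl-3-(trimethylsilyl)prop-2-en-1-ol
Product: 12 [(1Z)-3-bromo-2-methylprop-1-en-1-yl]trimethylsilane
Conditions: CBr4, PPh3, CH2Cl2, 0 °C
Reagents that add atoms: carbon tetrabromide (BrC(Br)(Br)Br)
Why: Appel bromination of the primary allylic alcohol without touching the alkene geometry.

Step 9
Reactants: 12 [(1Z)-3-bromo-2-methylprop-1-en-1-yl]trimethylsilane
Product: 14 (4Z)-4-methyl-5-(trimethylsilyl)pent-4-enal, via alkylated hydrazone 13 (not isolated)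
Conditions: acetaldehyde N,N-dimethylhydrazone, LiN(iPr)2, THF, 0 °C; add 12, −78 → 0 °C; then aq. oxalic acid, Et2O, rt
Reagents that add atoms: acetaldehyde N,N-dimethylhydrazone (CC=NN(C)C); water (O)
Why: Corey–Enders azaenolate alkylation with the reactive allylic bromide adds the two-carbon aldehyde unit (C2, C3), and mild hydrolysis releases the aldehyde.

**Fragment C (vinyl iodide 19)**

Step 10
Reactants: 15 but-2-yne-1,4-diol
Product: 16 4-[(4-methoxybenzyl)oxy]but-2-yn-1-ol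
Conditions: NaH (1 equiv), PMBCl, Bu4NI (cat.), THF, 0 °C → rt (diol in excess)
Reagents that add atoms: 4-methoxybenzyl chloride (COc1ccc(CCl)cc1)
Why: Statistical Williamson mono-etherification of the symmetrical diol.

Step 11
Reactants: 16 4-[(4-methoxybenzyl)oxy]but-2-yn-1-ol
Product: 18 (2Z)-3-iodo-4-[(4-methoxybenzyl)oxy]but-2-en-1-ol, via cyclic alkenylaluminate 17 (not isolated)
Conditions: NaAlH2(OCH2CH2OMe)2, THF, 0 °C → rt; then I2, −78 °C
Reagents that add atoms: iodine (II)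
Why: Hydroxyl-directed trans-hydroalumination places aluminium on the distal alkyne carbon (C8) cis to the carbinol, and iodinolysis with retention gives the (Z)-iodide.

Step 12
Reactants: 18 (2Z)-3-iodo-4-[(4-methoxybenzyl)oxy]but-2-en-1-ol
Product: 19 tert-butyl{[(2Z)-3-iodo-4-[(4-methoxybenzyl)oxy]but-2-en-1-yl]oxy}dimethylsilane
Conditions: TBSCl, imidazole, DMF, rt
Reagents that add atoms: tert-butyldimethylsilyl chloride (CC(C)(C)[Si](C)(C)Cl)
Why: Standard silylation of the primary alcohol (the later C19 oxygen).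

**Main line**

Step 13
Reactants: 6 (4R)-4-[(4-methoxybenzyl)oxy]-2-methylcyclohex-2-en-1-one; 14 (4Z)-4-methyl-5-(trimethylsilyl)pent-4-enal
Product: 21 C14-ketone aldol adduct (1β-Me; 1α-[(2S)-2-hydroxy chain C2–C6 ending in (5Z)-C(Me)=CH-SiMe3]; 10β-CH2SiMe2(OiPr); 11α-OPMB), via magnesium enolate 20 (not isolated)
Conditions: (iPrO)Me2SiCH2MgCl (2.4 equiv), CuI (1.2 equiv), THF, −78 → −30 °C; then 14, −78 °C; pH 7 buffer
Reagents that add atoms: (isopropoxydimethylsilyl)methylmagnesium chloride (CC(C)O[Si](C)(C)C[Mg]Cl)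
Why: Cuprate 1,4-addition anti to the C11 ether sets C10 and gives the C1 enolate regiospecifically, which undergoes an intermolecular aldol with 14 anti to the new C10 substituent through a Zimmerman–Traxler chair (aldehyde chain equatorial), setting the quaternary C1 and the 2S carbinol.

Step 14
Reactants: 21 C14-ketone aldol adduct
Product: 22 (2S,14S)-anti-1,3-diol (14α-OH)
Conditions: Me4NBH(OAc)3, MeCN/AcOH, −30 °C (crude 21)
Reagents that add atoms: none
Why: Evans–Saksena reduction, in which the C2 alkoxyborohydride delivers hydride intramolecularly through a chair transition state with Me-15 axial to give the 1,3-anti diol (14α-OH).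

Step 15
Reactants: 22 (2S,14S)-anti-1,3-diol
Product: 23 2,9,14-triol (C9 = CH2OH)
Conditions: H2O2 (30%), KF, KHCO3, THF/MeOH, rt
Reagents that add atoms: hydrogen peroxide (OO)
Why: Tamao–Kumada oxidation converts the alkoxysilyl-methyl group into the hydroxymethyl group without touching the C-SiMe3 vinylsilane.

Step 16
Reactants: 23 2,9,14-triol
Product: 24 2,14-O-isopropylidene acetal with free C9 primary alcohol
Conditions: 2,2-dimethoxypropane, PPTS (cat.), CH2Cl2, rt
Reagents that add atoms: 2,2-dimethoxypropane (COC(C)(C)OC)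
Why: Acetonide formation is possible only across the 1,3-diol (C2/C14), since the primary alcohol is 1,4 to both.

Step 17
Reactants: 24 2,14-O-isopropylidene acetal
Product: 25 C9 aldehyde
Conditions: DMP, pyridine, CH2Cl2, 0 °C → rt
Reagents that add atoms: none
Why: Dess–Martin oxidation under buffered, non-basic conditions avoids epimerisation at C10 and β-elimination of the C11 ether.

Step 18
Reactants: 25 C9 aldehyde; 19 tert-butyl{[(2Z)-3-iodo-4-[(4-methoxybenzyl)oxy]but-2-en-1-yl]oxy}dimethylsilane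
Product: 26 C9 allylic alcohols (both C9 epimers; C8=C17 with C9 cis to C19; 7-OPMB; 19-OTBS)
Conditions: CrCl2 (6 equiv), NiCl2 (2 mol%), DMSO, rt
Reagents that add atoms: none
Why: Intermolecular Nozaki–Hiyama–Kishi coupling adds the alkenylchromium (geometry retained) chemoselectively to the hindered aldehyde under non-basic conditions, and the C9 configuration is reset in the next two steps.

Step 19
Reactants: 26 C9 allylic alcohols
Product: 27 C9 enone
Conditions: DMP, pyridine, CH2Cl2, 0 °C → rt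
Reagents that add atoms: none
Why: Dess–Martin oxidation converges both epimers to one enone.

Step 20
Reactants: 27 C9 enone
Product: 28 (9S)-allylic alcohol
Conditions: NaBH4, CeCl3·7H2O, MeOH, −78 °C
Reagents that add atoms: none
Why: Luche 1,2-reduction under Felkin–Anh control, with hydride entering anti to the quaternary C1 arm of C10 (enone arm gauche to H-10), which gives the 9S carbinol.

Step 21
Reactants: 28 (9S)-allylic alcohol
Product: 29 (9S)-9-acetate
Conditions: Ac2O, pyridine, DMAP (cat.), rt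
Reagents that add atoms: acetic anhydride (CC(=O)OC(C)=O)
Why: DMAP-catalysed acylation installs the final C9 acetate, which also blocks O9 from later lactonisation.

Step 22
Reactants: 29 (9S)-9-acetate
Product: 30 7,11-diol (primary allylic C7-OH and 11α-OH)
Conditions: DDQ (2.6 equiv), CH2Cl2/pH 7 buffer, 0 °C
Reagents that add atoms: none
Why: Oxidative cleavage of both 4-methoxybenzyl ethers by DDQ (benzylic oxocarbenium, hydrolysis) leaves silyl, acetal and acetate groups intact.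

Step 23
Reactants: 30 7,11-diol
Product: 31 8,17-epoxy alcohol
Conditions: Ti(OiPr)4 (1.2 equiv), D-(−)-diethyl tartrate (1.4 equiv), t-BuOOH, 4 Å MS, CH2Cl2, −20 °C
Reagents that add atoms: tert-butyl hydroperoxide (CC(C)(C)OO)
Why: Sharpless asymmetric epoxidation of the primary (E)-2,3-disubstituted allylic alcohol, where the D-tartrate delivers oxygen to the face that fixes C8 as in the target (reagent control).

Step 24
Reactants: 31 8,17-epoxy alcohol
Product: 32 7,8,11-triol with the C17 methyl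
Conditions: Me2CuLi (6 equiv, from MeLi and CuI), Et2O, −40 → 0 °C
Reagents that add atoms: lithium dimethylcuprate ([Li+].C[Cu-]C)
Why: SN2 epoxide opening by the cuprate at C17, the only epoxide carbon that is not fully substituted, with inversion gives the tertiary C8-OH and the C17 methyl stereocentre as in the target.

Step 25
Reactants: 32 7,8,11-triol
Product: 33 C7 aldehyde and C11 ketone with free tertiary 8-OH
Conditions: DMP (3 equiv), pyridine, CH2Cl2, 0 °C → rt
Reagents that add atoms: none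
Why: Dess–Martin oxidation converts the primary and the secondary alcohol at once, and the tertiary alcohol cannot be oxidised.

Step 26
Reactants: 33 C7 aldehyde and C11 ketone
Product: 34 8-O-triethylsilyl ether
Conditions: Et3SiOTf, 2,6-lutidine, CH2Cl2, −78 °C
Reagents that add atoms: triethylsilyl trifluoromethanesulfonate (CC[Si](CC)(CC)OS(=O)(=O)C(F)(F)F)
Why: Silyl triflate silylation of the tertiary alcohol at low temperature (the aldehyde has no α-hydrogen) provides a non-chelating α-silyloxy aldehyde for the ring closure.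

Step 27
Reactants: 34 8-O-triethylsilyl ether
Product: 35 (5Z)-6-iodo alkene
Conditions: NIS, (CF3)2CHOH, 0 °C, 10 min
Reagents that add atoms: N-iodosuccinimide (O=C1CCC(=O)N1I)
Why: Stereoretentive iododesilylation (ipso attack through the β-silyl cation) unmasks the (Z)-vinyl iodide when no other alkene or electron-rich arene is present.

Step 28
Reactants: 35 (5Z)-6-iodo alkene
Product: 36 ten-membered carbocycle with (7S)-7-OH
Conditions: CrCl2 (10 equiv), NiCl2 (10 mol%), DMSO/THF, 2 mM, rt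
Reagents that add atoms: none
Why: Intramolecular Nozaki–Hiyama–Kishi reaction, aldehyde-selective over the C11 ketone, with polar Felkin–Anh addition (C8-OSiEt3 antiperiplanar, larger C9 arm next to the carbonyl oxygen) giving 7S.

Step 29
Reactants: 36 ten-membered carbocycle
Product: 37 7,8-bis(triethylsilyl) ether
Conditions: Et3SiOTf, 2,6-lutidine, CH2Cl2, −78 → −40 °C
Reagents that add atoms: triethylsilyl trifluoromethanesulfonate (CC[Si](CC)(CC)OS(=O)(=O)C(F)(F)F)
Why: Silylation removes the last free hydroxyl before the strong-base step.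

Step 30
Reactants: 37 7,8-bis(triethylsilyl) ether
Product: 39 C11 enol triflate (Δ11,12), via potassium enolate 38 (not isolated)
Conditions: KN(SiMe3)2 (1.1 equiv), THF, −78 °C; then PhNTf2
Reagents that add atoms: N-phenylbis(trifluoromethanesulfonimide) (O=S(=O)(N(c1ccccc1)S(=O)(=O)C(F)(F)F)C(F)(F)F)
Why: Kinetic deprotonation at the unhindered C12 methylene (H-10 is shielded by the quaternary C1, so the C9 acetate is not eliminated), followed by O-triflation.

Step 31
Reactants: 39 C11 enol triflate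
Product: 40 11-methyl-Δ11,12 macrocycle
Conditions: Me2Zn, Pd(PPh3)4 (5 mol%), THF, 0 °C → rt
Reagents that add atoms: dimethylzinc (C[Zn]C)
Why: Negishi cross-coupling of the enol triflate installs C20 and fixes the ring A double bond regiochemically while tolerating the acetate.

Step 32
Reactants: 40 11-methyl-Δ11,12 macrocycle
Product: 41 pentaol (2,7,8,14,19-OH; 9-OAc)
Conditions: HF (48% aq.), MeCN, 0 °C → rt
Reagents that add atoms: none
Why: Acidic fluoride removes the three silyl ethers and hydrolyses the strained anti-1,3-diol acetonide in one operation.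

Step 33
Reactants: 41 pentaol
Product: 43 lactone triol (2,8,14-OH; 9-OAc), via lactol 42 (not isolated)
Conditions: TEMPO (20 mol%), PhI(OAc)2 (2.5 equiv), CH2Cl2, rt
Reagents that add atoms: none
Why: TEMPO-catalysed oxidation is selective for the only primary alcohol (C19), whose aldehyde is trapped by the C7 hydroxyl as the five-membered lactol and oxidised on to the γ-lactone.

Step 34
Reactants: 43 lactone triol
Product: 44 target CNP0187165.2
Conditions: Ac2O, pyridine, DMAP (cat.), CH2Cl2, rt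
Reagents that add atoms: acetic anhydride (CC(=O)OC(C)=O)
Why: DMAP-catalysed acetylation of the two secondary alcohols (C2, C14), which the hindered tertiary C8 hydroxyl does not undergo under these conditions.

**Compound list**
1 | 1,4-dioxaspiro[4.5]dec-6-en-8-one | O=C1C=CC2(CC1)OCCO2 | starting material
2 | (8R)-1,4-dioxaspiro[4.5]dec-6-en-8-ol | O[C@H]1C=CC2(CC1)OCCO2 | intermediate
3 | (8R)-8-[(4-methoxybenzyl)oxy]-1,4-dioxaspiro[4.5]dec-6-ene | COc1ccc(CO[C@H]2C=CC3(CC2)OCCO3)cc1 | intermediate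
4 | (4R)-4-[(4-methoxybenzyl)oxy]cyclohex-2-en-1-one | COc1ccc(CO[C@H]2C=CC(=O)CC2)cc1 | intermediate
5 | (4R)-2-iodo-4-[(4-methoxybenzyl)oxy]cyclohex-2-en-1-one | COc1ccc(CO[C@H]2C=C(I)C(=O)CC2)cc1 | intermediate
6 | (4R)-4-[(4-methoxybenzyl)oxy]-2-methylcyclohex-2-en-1-one | COc1ccc(CO[C@H]2C=C(C)C(=O)CC2)cc1 | intermediate
7 | prop-2-yn-1-ol | C#CCO | starting material
8 | bromomagnesium (2Z)-3-(bromomagnesio)-2-methylprop-2-en-1-olate | C/C(CO[Mg]Br)=C/[Mg]Br | intermediate (not isolated)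
9 | (2Z)-3-iodo-2-methylprop-2-en-1-ol | C/C(CO)=C/I | intermediate
10 | (2Z)-2-methyl-3-(trimethylsilyl)prop-2-en-1-yl trimethylsilyl ether | C/C(CO[Si](C)(C)C)=C/[Si](C)(C)C | intermediate (not isolated)
11 | (2Z)-2-methyl-3-(trimethylsilyl)prop-2-en-1-ol | C/C(CO)=C/[Si](C)(C)C | intermediate
12 | [(1Z)-3-bromo-2-methylprop-1-en-1-yl]trimethylsilane | C/C(CBr)=C/[Si](C)(C)C | intermediate
13 | (4Z)-4-methyl-5-(trimethylsilyl)pent-4-enal N,N-dimethylhydrazone | CN(C)N=CCC/C(C)=C\[Si](C)(C)C | intermediate (not isolated)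
14 | (4Z)-4-methyl-5-(trimethylsilyl)pent-4-enal | O=CCC/C(C)=C\[Si](C)(C)C | intermediate
15 | but-2-yne-1,4-diol | OCC#CCO | starting material
16 | 4-[(4-methoxybenzyl)oxy]but-2-yn-1-ol | COc1ccc(COCC#CCO)cc1 | intermediate
17 | sodium cyclic (Z)-alkenylaluminate (Al bound to O19 and C8 in a five-membered ring; two 2-methoxyethoxy ligands) | COCCO[Al-]1(OCCOC)OCC=C1COCc1ccc(OC)cc1.[Na+] | intermediate (not isolated)
18 | (2Z)-3-iodo-4-[(4-methoxybenzyl)oxy]but-2-en-1-ol | COc1ccc(COC/C(I)=C/CO)cc1 | intermediate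
19 | tert-butyl{[(2Z)-3-iodo-4-[(4-methoxybenzyl)oxy]but-2-en-1-yl]oxy}dimethylsilane | COc1ccc(COC/C(I)=C/CO[Si](C)(C)C(C)(C)C)cc1 | intermediate
20 | chloromagnesium C1(14)-enolate of the 1,4-adduct (10β-CH2SiMe2(OiPr); 11α-OPMB) | Cl[Mg]OC1=C(C)[C@@H](C[Si](C)(C)OC(C)C)[C@H](OCc2ccc(OC)cc2)CC1 | intermediate (not isolated)
21 | C14-ketone aldol adduct: 1β-Me; 1α-[(2S)-CH(OH)CH2CH2C(Me)=CH-SiMe3, 5Z]; 10β-CH2SiMe2(OiPr); 11α-OPMB (11R) | O=C1CC[C@@H](OCc2ccc(OC)cc2)[C@H](C[Si](C)(C)OC(C)C)[C@@]1(C)[C@@H](O)CC/C(C)=C\[Si](C)(C)C | intermediate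
22 | (2S,14S)-anti-1,3-diol of 21 (14α-OH) | O[C@H]1CC[C@@H](OCc2ccc(OC)cc2)[C@H](C[Si](C)(C)OC(C)C)[C@@]1(C)[C@@H](O)CC/C(C)=C\[Si](C)(C)C | intermediate
23 | 2,9,14-triol (10β-CH2OH) | O[C@H]1CC[C@@H](OCc2ccc(OC)cc2)[C@H](CO)[C@@]1(C)[C@@H](O)CC/C(C)=C\[Si](C)(C)C | intermediate
24 | 2,14-O-isopropylidene acetal of 23 (free C9-OH) | CC1(C)O[C@H]2CC[C@@H](OCc3ccc(OC)cc3)[C@H](CO)[C@@]2(C)[C@@H](O1)CC/C(C)=C\[Si](C)(C)C | intermediate
25 | C9 aldehyde (10β-CHO) | CC1(C)O[C@H]2CC[C@@H](OCc3ccc(OC)cc3)[C@H](C=O)[C@@]2(C)[C@@H](O1)CC/C(C)=C\[Si](C)(C)C | intermediate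
26 | C9 allylic alcohols, both C9 epimers (C8=C17 with C9 cis to C19; 7-OPMB; 19-OTBS) | CC1(C)O[C@H]2CC[C@@H](OCc3ccc(OC)cc3)[C@H](C(O)/C(COCc3ccc(OC)cc3)=C\CO[Si](C)(C)C(C)(C)C)[C@@]2(C)[C@@H](O1)CC/C(C)=C\[Si](C)(C)C | intermediate
27 | C9 enone | CC1(C)O[C@H]2CC[C@@H](OCc3ccc(OC)cc3)[C@H](C(=O)/C(COCc3ccc(OC)cc3)=C\CO[Si](C)(C)C(C)(C)C)[C@@]2(C)[C@@H](O1)CC/C(C)=C\[Si](C)(C)C | intermediate
28 | (9S)-allylic alcohol | CC1(C)O[C@H]2CC[C@@H](OCc3ccc(OC)cc3)[C@H]([C@H](O)/C(COCc3ccc(OC)cc3)=C\CO[Si](C)(C)C(C)(C)C)[C@@]2(C)[C@@H](O1)CC/C(C)=C\[Si](C)(C)C | intermediate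
29 | (9S)-9-acetate | CC1(C)O[C@H]2CC[C@@H](OCc3ccc(OC)cc3)[C@H]([C@H](OC(C)=O)/C(COCc3ccc(OC)cc3)=C\CO[Si](C)(C)C(C)(C)C)[C@@]2(C)[C@@H](O1)CC/C(C)=C\[Si](C)(C)C | intermediate
30 | 7,11-diol (9-OAc; 19-OTBS) | CC1(C)O[C@H]2CC[C@@H](O)[C@H]([C@H](OC(C)=O)/C(CO)=C\CO[Si](C)(C)C(C)(C)C)[C@@]2(C)[C@@H](O1)CC/C(C)=C\[Si](C)(C)C | intermediate
31 | 8,17-epoxy alcohol (C8 as in 44; C17 epoxide carbon to be inverted) | CC1(C)O[C@H]2CC[C@@H](O)[C@H]([C@H](OC(C)=O)[C@]3(CO)O[C@@H]3CO[Si](C)(C)C(C)(C)C)[C@@]2(C)[C@@H](O1)CC/C(C)=C\[Si](C)(C)C | intermediate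
32 | 7,8,11-triol with C17 methyl (C8, C17 as in 44) | CC1(C)O[C@H]2CC[C@@H](O)[C@H]([C@H](OC(C)=O)[C@@](O)(CO)[C@@H](C)CO[Si](C)(C)C(C)(C)C)[C@@]2(C)[C@@H](O1)CC/C(C)=C\[Si](C)(C)C | intermediate
33 | C7 aldehyde, C11 ketone, free 8-OH | CC1(C)O[C@H]2CCC(=O)[C@H]([C@H](OC(C)=O)[C@@](O)(C=O)[C@@H](C)CO[Si](C)(C)C(C)(C)C)[C@@]2(C)[C@@H](O1)CC/C(C)=C\[Si](C)(C)C | intermediate
34 | 8-O-triethylsilyl ether of 33 | CC1(C)O[C@H]2CCC(=O)[C@H]([C@H](OC(C)=O)[C@@](O[Si](CC)(CC)CC)(C=O)[C@@H](C)CO[Si](C)(C)C(C)(C)C)[C@@]2(C)[C@@H](O1)CC/C(C)=C\[Si](C)(C)C | intermediate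
35 | (5Z)-6-iodo alkene (seco aldehyde) | CC1(C)O[C@H]2CCC(=O)[C@H]([C@H](OC(C)=O)[C@@](O[Si](CC)(CC)CC)(C=O)[C@@H](C)CO[Si](C)(C)C(C)(C)C)[C@@]2(C)[C@@H](O1)CC/C(C)=C\I | intermediate
36 | ten-membered carbocycle, (7S)-7-OH, 11-oxo, (5Z) | CC1(C)O[C@H]2CCC(=O)[C@@H]3[C@H](OC(C)=O)[C@](O[Si](CC)(CC)CC)([C@@H](C)CO[Si](C)(C)C(C)(C)C)[C@@H](O)/C=C(/C)CC[C@H](O1)[C@@]23C | intermediate
37 | 7,8-bis(triethylsilyl) ether of 36 | CC1(C)O[C@H]2CCC(=O)[C@@H]3[C@H](OC(C)=O)[C@](O[Si](CC)(CC)CC)([C@@H](C)CO[Si](C)(C)C(C)(C)C)[C@@H](O[Si](CC)(CC)CC)/C=C(/C)CC[C@H](O1)[C@@]23C | intermediate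
38 | potassium C11(12)-enolate of 37 | CC1(C)O[C@H]2CC=C([O-])[C@@H]3[C@H](OC(C)=O)[C@](O[Si](CC)(CC)CC)([C@@H](C)CO[Si](C)(C)C(C)(C)C)[C@@H](O[Si](CC)(CC)CC)/C=C(/C)CC[C@H](O1)[C@@]23C.[K+] | intermediate (not isolated)
39 | C11 enol triflate (Δ11,12) | CC1(C)O[C@H]2CC=C(OS(=O)(=O)C(F)(F)F)[C@@H]3[C@H](OC(C)=O)[C@](O[Si](CC)(CC)CC)([C@@H](C)CO[Si](C)(C)C(C)(C)C)[C@@H](O[Si](CC)(CC)CC)/C=C(/C)CC[C@H](O1)[C@@]23C | intermediate
40 | 11-methyl-Δ11,12 protected macrocycle | CC1(C)O[C@H]2CC=C(C)[C@@H]3[C@H](OC(C)=O)[C@](O[Si](CC)(CC)CC)([C@@H](C)CO[Si](C)(C)C(C)(C)C)[C@@H](O[Si](CC)(CC)CC)/C=C(/C)CC[C@H](O1)[C@@]23C | intermediate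
41 | pentaol (2,7,8,14,19-OH; 9-OAc) | O[C@H]1CC=C(C)[C@@H]2[C@H](OC(C)=O)[C@](O)([C@@H](C)CO)[C@@H](O)/C=C(/C)CC[C@H](O)[C@@]12C | intermediate
42 | C19 lactol (O7–C19 hemiacetal) | O[C@H]1CC=C(C)[C@@H]2[C@H](OC(C)=O)[C@@]3(O)[C@H](/C=C(/C)CC[C@H](O)[C@@]12C)OC(O)[C@@H]3C | intermediate (not isolated)
43 | lactone triol (2,8,14-OH; 9-OAc) | O[C@H]1CC=C(C)[C@@H]2[C@H](OC(C)=O)[C@@]3(O)[C@H](/C=C(/C)CC[C@H](O)[C@@]12C)OC(=O)[C@@H]3C | intermediate
44 | CNP0187165.2: (1S,2S,5Z,7S,8S,9S,10S,14S,17R)-2,9,14-triacetoxy-8-hydroxybriara-5,11-diene γ-lactone (C19 → O7) | CC(=O)O[C@H]1CC=C(C)[C@@H]2[C@H](OC(C)=O)[C@@]3(O)[C@H](/C=C(/C)CC[C@H](OC(C)=O)[C@@]12C)OC(=O)[C@@H]3C | target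

**Totals**
Total steps: 34. Longest linear sequence: 27 steps (steps 1–5, then 13–34, from compound 1).

**Three steps most likely to fail, and fallbacks**

Step 13 (three-component conjugate addition/aldol). The silylmethyl cuprate may add sluggishly to the α-methyl enone, or the magnesium enolate may give poor C1/C2 selectivity. The fallback sets out from 6: the cuprate addition is run with Me3SiCl present so that the regiodefined enolate is isolated as the trimethylsilyl enol ether F1. F1 is then joined to 14 in a BF3·OEt2-mediated Mukaiyama aldol (CH2Cl2, −78 °C), an open transition state with the same approach anti to the C10 substituent. It comes back to the route at 21.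

Step 20 (Felkin-controlled Luche reduction). If reduction of 27 does not favour the 9S carbinol, the fallback sets out from 26. Its Felkin-derived major component, the (9R)-allylic alcohol F2, is separated and inverted in a Mitsunobu reaction with acetic acid (PPh3, diisopropyl azodicarboxylate, toluene, 0 °C). This gives the (9S)-acetate directly and comes back to the route at 29, skipping steps 19–21 for that material.

Step 28 (Cr/Ni macrocyclisation). If ring closure is poor or the C7 epimer dominates, the fallback sets out from 35. Pd(PPh3)4 with Bu3SnH reduces the vinyl iodide to the 1,1-disubstituted alkene aldehyde F3. An intermolecular Nozaki–Hiyama–Kishi addition of vinyl bromide (CrCl2, NiCl2 cat., DMSO), aldehyde-selective and under open-chain Felkin–Anh control, then gives the (7S)-allylic alcohol F4. Ring-closing metathesis with the second-generation Grubbs catalyst (toluene, 80 °C, 1 mM) forms C5=C6, with the Z geometry imposed by the ten-membered ring, and comes back to the route at 36.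

**Further compounds**
F1 | step 13 | trimethylsilyl enol ether of the 1,4-adduct (C1=C14-OSiMe3; 10β-CH2SiMe2(OiPr); 11α-OPMB) | C[Si](C)(C)OC1=C(C)[C@@H](C[Si](C)(C)OC(C)C)[C@H](OCc2ccc(OC)cc2)CC1
F2 | step 20 | (9R)-allylic alcohol (C9 epimer of 28) | CC1(C)O[C@H]2CC[C@@H](OCc3ccc(OC)cc3)[C@H]([C@@H](O)/C(COCc3ccc(OC)cc3)=C\CO[Si](C)(C)C(C)(C)C)[C@@]2(C)[C@@H](O1)CC/C(C)=C\[Si](C)(C)C
F3 | step 28 | des-iodo aldehyde with C5(Me)=CH2 terminus | CC1(C)O[C@H]2CCC(=O)[C@H]([C@H](OC(C)=O)[C@@](O[Si](CC)(CC)CC)(C=O)[C@@H](C)CO[Si](C)(C)C(C)(C)C)[C@@]2(C)[C@@H](O1)CCC(C)=C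
F4 | step 28 | (7S)-allylic alcohol diene (C7-vinyl carbinol; C5(Me)=CH2) | CC1(C)O[C@H]2CCC(=O)[C@H]([C@H](OC(C)=O)[C@@](O[Si](CC)(CC)CC)([C@@H](O)C=C)[C@@H](C)CO[Si](C)(C)C(C)(C)C)[C@@]2(C)[C@@H](O1)CCC(C)=C
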